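Take the late readings of both earlier runs and divide the summed target by the summed target and isomer of the product.

| flask | starting material | gas | remark | time |
|---|---|---|---|---|
| Tuesday's | 13 mM (fed, over 40 h) | 6.3 mM (held) | run made earlier |  |
| Friday's | 30 mM (fed, over 40 h) | 6.3 mM (held) | run made earlier |  |
| flask | 20 mM (fed, over 40 h) | 6.3 mM (held) |  | 15 d |

| run | time / d | starting material / % | target / % | isomer of the product / % |
|---|---|---|---|---|
| Tuesday's | 1.67 | 13 | 30 | 45 |
| Tuesday's | 4.00 | 1 | 33 | 52 |
| Tuesday's | 5.00 | 0 | 35 | 54 |
| Tuesday's | 8.00 | 3 | 33 | 53 |
| Tuesday's | 10.0 | 1 | 37 | 53 |
| Friday's | 1.67 | 34 | 28 | 34 |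
| Friday's | 4.00 | 0 | 38 | 58 |
| Friday's | 5.00 | 0 | 36 | 60 |
| Friday's | 8.00 | 0 | 38 | 58 |
| Friday's | 10.0 | 0 | 35 | 55 |

(standard deviation of a reading: 1.5 percentage points)

- what was read earlier has a scatter of 1.5 percentage points, one standard deviation
- at the start none of the gas is in solution
- the reaction counts as stopped when no species that holds the starting material changes by six tenths of a point or more over the second half of the time

* at 15 d, what has stopped the reaction, if anything has (it is still moving / forward and back rates have come level / all of the starting material has reacted)
* how much of the starting material has reacted by 15 d
* how much target there is at 15 d, in percent of the starting material charged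
* how much isomer of the product there is at 15 d, in percent of the starting material charged

From 4.00 d on, this gives 0.391, the target share, c(target)/(c(target) + c(isomer of the product)). The pair itself reads 87.5% on Tuesday and 94.5% on Friday. Placed by charge between these two readings, my estimate of the pair in the flask is 90.4%, so my own reckoning gives 35.4% target and 55.0% isomer of the product, slightly below the forecast.

The forecast says all of the starting material has reacted, with conversion 100%, target 36% and isomer of the product 56%, noting that “The target share is about 0.39 in both runs”.

The flask gives all of the starting material has reacted, with conversion 100%, target 35.0% and isomer of the product 56.0%.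

    starting material + coupling partner → target (k = 48.0 /M/h)
    starting material + 2 coupling partner → side product (k = 1900 /M²/h)
    gas ⇌ coupling partner, rate k3*(csat - [coupling partner]) (kL = 0.120 /h)
    target ⇌ isomer of the product (K = 1.60, k = 0.390 /h)

The flask's target stands at 35.0%, not the 91.1% of the same run with the target–isomer step struck out, because that step drains it. The step's relaxation half-life, 1.09 h, is short against 15 d, and the equilibrium share (thermodynamic control) is 0.385. The target share read earlier, 0.391, applied to the flask's pair of 91.0%, gives 35.6% target. Applied to the pair of 88.0% in the neighbour flask with 12 mM of starting material, it gives 34.5% target, and that neighbour flask holds 33.9% target.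

Readings and results are simulated for substances that don't exist, and the scatter is random.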